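## Retrosynthetic overview

1. Target 17 ⇒ seco furan 14 by a late oxidative ring expansion. The 3-methylfuran ring supplies C3–C6 (furan O becomes the C3 ketone, the 4Z alkene is fixed by the ring). The freed C6 aldehyde is captured by C7 of the tethered 2-(methoxycarbonyl)allyl bromide. The ten-membered carbocycle closes first (C6–C7), the cis-fused γ-lactone second (O6→C12), in the same flask.
2. 14 ⇒ diol 12 + (2S)-2-methylbutanoyl chloride (C8 ester). 12 ⇒ β-hydroxy methyl ketone 7 + (E)-alkenylzinc from alkyne 9 (C1–C10 bond, C10 set by 1,3-chelation control).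
3. 7 ⇒ bromo-enal 4 + acetone enol ether (catalytic enantioselective aldol, C8–C9 bond, sets C8).
4. 4 ⇒ Morita–Baylis–Hillman adduct of 2,2-dimethoxyacetaldehyde and methyl acrylate; 9 ⇒ 3-methylfuran-2-carbaldehyde by one-carbon homologation.

Assumption and labels: 1 (as its 60% aqueous solution), 2, 5, 8 and 13 are bought. The SMILES is read as 6S,7R,8R,10R,2′S with 1E,4Z alkenes and a cis-fused lactone; C1–C10 are the carbocycle atoms (C3 ketone, C6 and C8 oxygen-bearing, C10 tertiary carbinol) and C11–C13 the methylene-lactone carbons.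

## Route

Step 1
Reactants: 1 2,2-dimethoxyacetaldehyde; 2 methyl acrylate
Product: 3 methyl 3-hydroxy-4,4-dimethoxy-2-methylidenebutanoate (racemic)
Conditions: DABCO (0.5 equiv), 1,4-dioxane/H2O (1:1), rt
Reagents that add atoms: none
Why: Morita–Baylis–Hillman reaction of a highly electrophilic glyoxal-type aldehyde, accelerated by water; the carbinol centre formed is racemic and is erased in step 2.

Step 2
Reactants: 3 methyl 3-hydroxy-4,4-dimethoxy-2-methylidenebutanoate
Product: 4 methyl (2Z)-2-(bromomethyl)-4-oxobut-2-enoate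
Conditions: 48% aq HBr, H2SO4 (cat.), CH2Cl2, 0 °C → rt
Reagents that add atoms: hydrogen bromide, Br; water, O
Why: acid-mediated SN2′ bromination (allylic transposition) of the Baylis–Hillman alcohol gives the thermodynamically preferred Z bromide (formyl trans to the ester, cis to CH2Br) while the same aqueous acid hydrolyses the dimethyl acetal; no stereocentre remains.

Step 3
Reactants: 4 methyl (2Z)-2-(bromomethyl)-4-oxobut-2-enoate; 5 2-methoxypropene
Product: 7 methyl (2Z,4R)-2-(bromomethyl)-4-hydroxy-6-oxohept-2-enoate, via methyl enol ether 6 (not isolated)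
Conditions: Ti(OiPr)4 / binaphthyl-derived tridentate Schiff-base ligand (antipode giving Re-face attack) / 3,5-di-tert-butylsalicylic acid (5 mol%), 2,6-di-tert-butyl-4-methylpyridine, 5 as solvent, 0 °C; then 2 M HCl, Et2O, 0 °C
Reagents that add atoms: water, O
Why: titanium–binaphthyl-catalysed enantioselective ene-type aldol addition of the acetone enol ether to the aldehyde under Lewis-acidic, base-free conditions that leave the allylic bromide alone, the ligand antipode being chosen so that the C–C bond forms on the Re face to give the 4R carbinol (C8), after which mild acid hydrolyses the enol ether to the methyl ketone.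

Step 4
Reactants: 8 3-methylfuran-2-carbaldehyde
Product: 9 2-ethynyl-3-methylfuran
Conditions: Me3SiCHN2, LiN(iPr)2, THF, −78 °C → rt
Reagents that add atoms: (trimethylsilyl)diazomethane, C[Si](C)(C)C=[N+]=[N-]
Why: Colvin rearrangement (addition of lithiated silyldiazomethane, Peterson-type loss of silanolate, loss of N2 and 1,2-hydride shift of the alkylidene carbene) homologates the aldehyde to the terminal alkyne; no stereocentre is involved.

Step 5
Reactants: 9 2-ethynyl-3-methylfuran; 7 methyl (2Z,4R)-2-(bromomethyl)-4-hydroxy-6-oxohept-2-enoate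
Product: 12 methyl (2Z,4R,6R,7E)-2-(bromomethyl)-4,6-dihydroxy-6-methyl-8-(3-methylfuran-2-yl)octa-2,7-dienoate, via alkenylzirconocene chloride 10 (not isolated), via alkenyl(methyl)zinc 11 (not isolated)
Conditions: 9 (2.5 equiv), Cp2Zr(H)Cl, CH2Cl2, rt; Me2Zn, toluene, −65 °C; then 7 (pre-treated with Me2Zn, 1.0 equiv), −40 → −10 °C; aq NH4Cl
Reagents that add atoms: none
Why: syn-hydrozirconation puts zirconium on the terminal carbon (E-alkenyl), Zr-to-Zn transmetalation gives a mild alkenylzinc that adds only to the ketone, and Cram-chelate-type 1,2-addition (the methylzinc alkoxide of the 4-hydroxyl binds the ketone in a six-membered chelate, the alkenyl group attacks axially with the ketone methyl equatorial) gives the 1,3-anti diol, that is 6R (C10), while at −40 °C the zinc alkoxide does not displace the cis allylic bromide.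

Step 6
Reactants: 12 methyl (2Z,4R,6R,7E)-2-(bromomethyl)-4,6-dihydroxy-6-methyl-8-(3-methylfuran-2-yl)octa-2,7-dienoate; 13 (2S)-2-methylbutanoyl chloride
Product: 14 methyl (2Z,4R,6R,7E)-2-(bromomethyl)-6-hydroxy-6-methyl-4-{[(2S)-2-methylbutanoyl]oxy}-8-(3-methylfuran-2-yl)octa-2,7-dienoate
Conditions: 13 (1.5 equiv), 2,4,6-collidine, CH2Cl2, −20 → 0 °C
Reagents that add atoms: none
Why: O-acylation (nucleophilic acyl substitution) of the secondary allylic alcohol with the tertiary alcohol inert, using a hindered pyridine base that neither quaternises the allylic bromide nor racemises the acid chloride through its ketene; the C8–O bond is untouched so C8 keeps its configuration, and O8 is now blocked from lactonising or cyclising onto the bromide.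

Step 7
Reactants: 14 methyl (2Z,4R,6R,7E)-2-(bromomethyl)-6-hydroxy-6-methyl-4-{[(2S)-2-methylbutanoyl]oxy}-8-(3-methylfuran-2-yl)octa-2,7-dienoate
Product: 17 (3aR,4R,6R,7E,10Z,11aS)-6-hydroxy-6,10-dimethyl-3-methylidene-2,9-dioxo-2,3,3a,4,5,6,9,11a-octahydrocyclodeca[b]furan-4-yl (2S)-2-methylbutanoate, via seco keto-enal 15 (not isolated), via macrocyclic hydroxy ester 16 (not isolated)
Conditions: N-bromosuccinimide (1.05 equiv), NaHCO3, THF/H2O (4:1), −10 °C; then dilution to 2 mM with THF/sat. aq NH4Cl, indium powder (3 equiv), rt → 40 °C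
Reagents that add atoms: water, O
Why: Proposed new method: an oxidative furan-to-carbocycle ring expansion (a carba-Achmatowicz reaction) in which bromonium attack at furan C5 and addition of water open the ring to the (Z)-4-oxo-2-enal 15 exactly as in the first half of an Achmatowicz rearrangement (furan oxygen becomes the C3 ketone, the 4Z geometry is inherited from the ring), but the freed C6 aldehyde is trapped by C7 of the tethered 2-(methoxycarbonyl)allylindium formed from the bromide in the same flask instead of by a side-chain hydroxyl, so the five-membered ring grows into the ten-membered carbocycle; the closed chair (Zimmerman–Traxler) transition state of the Z-configured allylindium gives the 6,7-syn adduct 16, the aldehyde adds to the face of C7 anti to the C9 chain in the allylic-strain-minimised conformer (C8–H eclipsing the alkene, acyloxy outside), which sets 7R and hence 6S, and the indium alkoxide closes the cis-fused lactone on C12; the closest known reactions are the Achmatowicz oxidative ring expansion of furfuryl alcohols, the N-bromosuccinimide oxidation of 2-alkylfurans to cis-enediones and the metal-mediated Barbier macro-allylation of ω-formyl 2-(bromomethyl)acrylates to ten-membered methylene lactones.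

## Compound list

1 | 2,2-dimethoxyacetaldehyde | COC(OC)C=O | starting material
2 | methyl acrylate | C=CC(=O)OC | starting material
3 | methyl 3-hydroxy-4,4-dimethoxy-2-methylidenebutanoate (racemic) | C=C(C(=O)OC)C(O)C(OC)OC | intermediate
4 | methyl (2Z)-2-(bromomethyl)-4-oxobut-2-enoate | BrC/C(C(=O)OC)=C\C=O | intermediate
5 | 2-methoxypropene | C=C(C)OC | starting material
6 | methyl (2Z,4R)-2-(bromomethyl)-4-hydroxy-6-methoxyhepta-2,6-dienoate (methyl enol ether) | BrC/C(C(=O)OC)=C\[C@H](O)CC(=C)OC | intermediate
7 | methyl (2Z,4R)-2-(bromomethyl)-4-hydroxy-6-oxohept-2-enoate | BrC/C(C(=O)OC)=C\[C@H](O)CC(C)=O | intermediate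
8 | 3-methylfuran-2-carbaldehyde | Cc1ccoc1C=O | starting material
9 | 2-ethynyl-3-methylfuran | C#Cc1occc1C | intermediate
10 | chloridobis(cyclopentadienyl)[(E)-2-(3-methylfuran-2-yl)ethenyl]zirconium | Cc1ccoc1/C=C/[Zr+2]Cl.c1cc[cH-]c1.c1cc[cH-]c1 | intermediate
11 | methyl[(E)-2-(3-methylfuran-2-yl)ethenyl]zinc | C[Zn]/C=C/c1occc1C | intermediate
12 | methyl (2Z,4R,6R,7E)-2-(bromomethyl)-4,6-dihydroxy-6-methyl-8-(3-methylfuran-2-yl)octa-2,7-dienoate | BrC/C(C(=O)OC)=C\[C@H](O)C[C@@](C)(O)/C=C/c1occc1C | intermediate
13 | (2S)-2-methylbutanoyl chloride | ClC(=O)[C@@H](C)CC | starting material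
14 | methyl (2Z,4R,6R,7E)-2-(bromomethyl)-6-hydroxy-6-methyl-4-{[(2S)-2-methylbutanoyl]oxy}-8-(3-methylfuran-2-yl)octa-2,7-dienoate | BrC/C(C(=O)OC)=C\[C@H](OC(=O)[C@@H](C)CC)C[C@@](C)(O)/C=C/c1occc1C | intermediate
15 | methyl (2Z,4R,6R,7E,10Z)-2-(bromomethyl)-6-hydroxy-6,10-dimethyl-4-{[(2S)-2-methylbutanoyl]oxy}-9,12-dioxododeca-2,7,10-trienoate (seco keto-enal) | BrC/C(C(=O)OC)=C\[C@H](OC(=O)[C@@H](C)CC)C[C@@](C)(O)/C=C/C(=O)/C(C)=C\C=O | intermediate
16 | methyl 2-[(1S,2S,3Z,6E,8R,10R)-2,8-dihydroxy-4,8-dimethyl-10-{[(2S)-2-methylbutanoyl]oxy}-5-oxocyclodeca-3,6-dien-1-yl]prop-2-enoate (macrocyclic hydroxy ester) | C=C(C(=O)OC)[C@H]1[C@@H](O)/C=C(/C)C(=O)/C=C/[C@](C)(O)C[C@H]1OC(=O)[C@@H](C)CC | intermediate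
17 | (3aR,4R,6R,7E,10Z,11aS)-6-hydroxy-6,10-dimethyl-3-methylidene-2,9-dioxo-2,3,3a,4,5,6,9,11a-octahydrocyclodeca[b]furan-4-yl (2S)-2-methylbutanoate | C=C1C(=O)O[C@H]2/C=C(/C)C(=O)/C=C/[C@](C)(O)C[C@@H](OC(=O)[C@@H](C)CC)[C@@H]12 | target

## Step count and risks

Total steps: 7. Longest linear sequence: 6 (steps 1, 2, 3, 5, 6, 7; step 4 is the side branch).

Steps most likely to fail:

First, step 7, the proposed ring expansion. Indium may reduce the doubly activated C4=C5 ene-dione. The allylindium can lose the C8 carboxylate by 1,4-elimination before it cyclises. The C6 alkoxide can be diverted through its C3 hemiketal to a furan. The facial selectivity at C7 rests on a conformational model. The fallback uses known reactions only and sets out from 14. Palladium-catalysed borylation of the allylic bromide (B2pin2, Pd2(dba)3, AsPh3, toluene, 50 °C) gives the allyl pinacolboronate F1, with boron on the primary carbon and the alkene geometry kept. Ordinary furan oxidation (N-bromosuccinimide, NaHCO3, THF/H2O, −10 °C) then gives the isolable boronate keto-enal F2. Warming F2 at 2 mM in toluene (60 °C) brings about a thermal intramolecular allylboration through the same closed chair transition state, with no reducing metal and no allyl-metal that can eliminate. Hydrolysis of the borate returns the hydroxy ester 16, where the route is rejoined; 16 lactonises to 17 as in step 7.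

Second, step 5, the alkenylzinc addition. The ketone may be too unreactive, the organozinc may attack the bromomethyl acrylate in an SN2′ sense, the zinc alkoxide may close a dihydrofuran onto the cis bromide, or the 1,3-control may be poor. The fallback builds the tertiary carbinol the other way round and sets out from 8 and 4. Claisen–Schmidt condensation of 8 with acetone (aq NaOH, rt) gives the enone F3. Its boron aldol with 4 (the antipode of B-chlorodiisopinocampheylborane that gives 4R, iPr2NEt, Et2O, −78 °C) gives the β-hydroxy enone F4. MeTi(OiPr)3 (CH2Cl2, −40 → 0 °C) then binds the 4-hydroxyl as a titanium alkoxide and hands methyl to the ketone from within (six-membered chair, alkenyl group equatorial), which is expected to give the same 1,3-anti diol. The sequence comes back at 12.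

Third, step 3, the catalytic aldol on the sensitive bromo-enal. Low enantioselectivity or attack of the enol ether on the allylic bromide would stop the route early. The fallback sets C8 before the bromoacrylate exists and sets out from 1. L-Proline-catalysed aldol of acetone with 1 (acetone/DMSO, rt) gives the hydroxy acetal F5. Acetal hydrolysis (1 M HCl, THF) gives the hydroxy aldehyde F6, used crude. Morita–Baylis–Hillman reaction of F6 with 2 (DABCO, 1,4-dioxane/H2O) gives the dihydroxy ester F7. The HBr/H2SO4 treatment of step 2 then brominates only the allylic carbinol in the SN2′ sense and the route is rejoined at 7.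

Further compounds
F1 | step 7 | methyl (2E,4R,6R,7E)-6-hydroxy-6-methyl-4-{[(2S)-2-methylbutanoyl]oxy}-8-(3-methylfuran-2-yl)-2-[(4,4,5,5-tetramethyl-1,3,2-dioxaborolan-2-yl)methyl]octa-2,7-dienoate | CC1(C)OB(C/C(C(=O)OC)=C\[C@H](OC(=O)[C@@H](C)CC)C[C@@](C)(O)/C=C/c2occc2C)OC1(C)C
F2 | step 7 | methyl (2E,4R,6R,7E,10Z)-6-hydroxy-6,10-dimethyl-4-{[(2S)-2-methylbutanoyl]oxy}-9,12-dioxo-2-[(4,4,5,5-tetramethyl-1,3,2-dioxaborolan-2-yl)methyl]dodeca-2,7,10-trienoate | CC1(C)OB(C/C(C(=O)OC)=C\[C@H](OC(=O)[C@@H](C)CC)C[C@@](C)(O)/C=C/C(=O)/C(C)=C\C=O)OC1(C)C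
F3 | step 5 | (3E)-4-(3-methylfuran-2-yl)but-3-en-2-one | CC(=O)/C=C/c1occc1C
F4 | step 5 | methyl (2Z,4R,7E)-2-(bromomethyl)-4-hydroxy-8-(3-methylfuran-2-yl)-6-oxoocta-2,7-dienoate | BrC/C(C(=O)OC)=C\[C@H](O)CC(=O)/C=C/c1occc1C
F5 | step 3 | (4R)-4-hydroxy-5,5-dimethoxypentan-2-one | COC(OC)[C@H](O)CC(C)=O
F6 | step 3 | (2R)-2-hydroxy-4-oxopentanal | O=C[C@H](O)CC(C)=O
F7 | step 3 | methyl (4R)-3,4-dihydroxy-2-methylidene-6-oxoheptanoate (mixture of C3 epimers) | C=C(C(=O)OC)C(O)[C@H](O)CC(C)=O
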